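**Plan**

Side-chain carbons are numbered C1' (benzylic CH2) to C16'. After removal of the O-protecting groups, the retrosynthesis cuts C9'–C10', then C1'–C2' (together with the C3' methyl), then C4'–C5'.
The C9'–C10' cut rests on the C6'=C7'–C8'–C9'–C10'=C11' 1,5-diene. C9' is a primary carbon that can be carried as a radical, released from a carboxyl group on C9' by loss of CO2. C10' is the hydrogen-bearing carbon of a trisubstituted alkene and can be carried as an (E)-alkenyl iodide. Both precursors are electrophiles and are joined reductively at nickel.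
Forward: geranyl acetate is cut down to a C7 enal ester (C5'–C9' plus the carboxyl carbon). Asymmetric propargylation adds C2'–C4' and sets C5'. Methylalumination/benzylation of the alkyne builds C2'=C3' and attaches ring A, which is carried intact as its dimethyl ether.
The ester is turned into a redox-active ester and coupled with the C9 alkenyl iodide to complete the C16 chain. Oxidative demethylation, reduction and desilylation then give the hydroquinone.
Stereochemistry: C5' (S) comes from chiral phosphoric acid-catalysed allenylboration. C2'=C3' and C10'=C11' (E) come from syn-methylalumination of terminal alkynes and stereoretentive couplings. C6'=C7' (E) comes from geranyl acetate.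

Key step: step 16

Remark: the single stereocentre C5' is (S) by CIP analysis; the sense of induction assumed for the phosphoric acid in step 11 is to be checked on 16 by Mosher ester analysis, and the antipodal catalyst used if it proves opposite.

**Route**

Step 1
Reactants: 1 5-bromo-2-methylpent-2-ene
Product: 2 6-methylhept-5-en-1-yne
Conditions: LiC≡CH·H2NCH2CH2NH2 (1.5 equiv), DMSO, 10 °C to rt
Reagents that add atoms: lithium acetylide–ethylenediamine complex, [Li+].[C-]#C.NCCN
Why: SN2 alkylation of an acetylide by a primary homoallylic bromide in DMSO should give the terminal enyne directly.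

Step 2
Reactants: 2 6-methylhept-5-en-1-yne
Product: 4 (E)-1-iodo-2,6-dimethylhepta-1,5-diene, via alkenylalane 3 (not isolated)
Conditions: AlMe3 (2 equiv), Cp2ZrCl2 (0.25 equiv), CH2Cl2, 0 °C to rt; then I2, THF, −30 to 0 °C
Reagents that add atoms: trimethylaluminium, C[Al](C)C; iodine, II
Why: Negishi zirconium-catalysed methylalumination adds Me and Al syn across the terminal alkyne with Me on the internal carbon, and iodinolysis with retention should fix the (E)-geometry of the future C10'=C11' alkene.

Step 3
Reactants: 5 4-methoxy-2-methylphenol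
Product: 6 2-hydroxy-5-methoxy-3-methylbenzaldehyde
Conditions: MgCl2, Et3N, (CH2O)n, MeCN, reflux
Reagents that add atoms: paraformaldehyde (as formaldehyde), C=O
Why: Casnati–Skattebøl ortho-formylation through the magnesium phenoxide should functionalise the only free position ortho to the hydroxyl group, the para position being blocked by OMe.

Step 4
Reactants: 6 2-hydroxy-5-methoxy-3-methylbenzaldehyde
Product: 7 2,5-dimethoxy-3-methylbenzaldehyde
Conditions: MeI, K2CO3, DMF, rt
Reagents that add atoms: iodomethane, CI
Why: Williamson O-methylation of the phenol should be clean.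

Step 5
Reactants: 7 2,5-dimethoxy-3-methylbenzaldehyde
Product: 8 (2,5-dimethoxy-3-methylphenyl)methanol
Conditions: NaBH4, MeOH, 0 °C
Reagents that add atoms: none
Why: Borohydride reduction of an aryl aldehyde should give the benzylic alcohol.

Step 6
Reactants: 8 (2,5-dimethoxy-3-methylphenyl)methanol
Product: 9 1-(chloromethyl)-2,5-dimethoxy-3-methylbenzene
Conditions: SOCl2, DMF (cat.), CH2Cl2, 0 °C to rt; used without storage
Reagents that add atoms: thionyl chloride, O=S(Cl)Cl
Why: Deoxychlorination of an electron-rich benzylic alcohol through the chlorosulfite should be fast and leave only gaseous by-products.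

Step 7
Reactants: 10 geranyl acetate
Product: 11 (2E)-3-methyl-6-oxohex-2-en-1-yl acetate
Conditions: O3 (1.0 equiv, metered), pyridine, CH2Cl2, −78 °C; then Me2S, −78 °C to rt
Reagents that add atoms: ozone, [O-][O+]=O
Why: Chemoselective ozonolysis should cleave the electron-rich terminal trisubstituted alkene, because the 2,3-alkene is deactivated by the allylic acetoxy group; the (E)-alkene that becomes C6'=C7' is untouched.

Step 8
Reactants: 11 (2E)-3-methyl-6-oxohex-2-en-1-yl acetate
Product: 12 (4E)-6-acetoxy-4-methylhex-4-enoic acid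
Conditions: NaClO2, NaH2PO4, 2-methylbut-2-ene, t-BuOH/H2O, 0 °C to rt
Reagents that add atoms: sodium chlorite, [Na+].[O-]Cl=O
Why: Pinnick oxidation should convert the aldehyde into the acid, the scavenger alkene protecting the trisubstituted alkene from hypochlorous acid.

Step 9
Reactants: 12 (4E)-6-acetoxy-4-methylhex-4-enoic acid
Product: 14 methyl (4E)-6-hydroxy-4-methylhex-4-enoate, via acetoxy ester 13 (not isolated)
Conditions: K2CO3, MeI, DMF, rt; then MeOH, rt
Reagents that add atoms: iodomethane, CI
Why: Carboxylate O-alkylation followed by carbonate-catalysed methanolysis of the allylic acetate in the same flask should give the hydroxy ester.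

Step 10
Reactants: 14 methyl (4E)-6-hydroxy-4-methylhex-4-enoate
Product: 15 methyl (4E)-4-methyl-6-oxohex-4-enoate
Conditions: MnO2 (activated, excess), CH2Cl2, rt
Reagents that add atoms: none
Why: Allylic oxidation with MnO2 should give the (E)-enal without touching the ester or the alkene geometry.

Step 11
Reactants: 15 methyl (4E)-4-methyl-6-oxohex-4-enoate
Product: 16 methyl (4E,6S)-6-hydroxy-4-methylnon-4-en-8-ynoate
Conditions: allenylboronic acid pinacol ester (1.5 equiv), (S)-3,3'-bis(2,4,6-triisopropylphenyl)-1,1'-binaphthyl-2,2'-diyl hydrogen phosphate (5 mol%), 4 Å molecular sieves, toluene, 0 °C; aqueous work-up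
Reagents that add atoms: allenylboronic acid pinacol ester, C=C=CB1OC(C)(C)C(C)(C)O1
Why: Chiral phosphoric acid-catalysed allenylboration (SE2' propargylation through a closed six-membered transition state with the catalyst hydrogen-bonded to the boronate) should deliver the propargyl group to the Si face of the enal under control of the (S)-catalyst and so set C5' as (S).

Step 12
Reactants: 16 methyl (4E,6S)-6-hydroxy-4-methylnon-4-en-8-ynoate
Product: 17 methyl (4E,6S)-6-[(tert-butyldimethylsilyl)oxy]-4-methylnon-4-en-8-ynoate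
Conditions: TBSCl, imidazole, DMF, rt
Reagents that add atoms: tert-butyldimethylsilyl chloride, CC(C)(C)[Si](C)(C)Cl
Why: Silylation of the secondary alcohol masks the allylic, homopropargylic oxygen against chelation-driven isomerisation and ionisation in the organoaluminium step and against acylation later.

Step 13
Reactants: 17 methyl (4E,6S)-6-[(tert-butyldimethylsilyl)oxy]-4-methylnon-4-en-8-ynoate; 9 1-(chloromethyl)-2,5-dimethoxy-3-methylbenzene
Product: 19 methyl (4E,6S,8E)-6-[(tert-butyldimethylsilyl)oxy]-10-(2,5-dimethoxy-3-methylphenyl)-4,8-dimethyldeca-4,8-dienoate, via alkenylalane 18 (not isolated)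
Conditions: AlMe3 (2.5 equiv), Cp2ZrCl2 (0.2 equiv), H2O (1 equiv), CH2Cl2, −20 °C; volatiles removed; then 9, zerovalent nickel catalyst from NiCl2(PPh3)2 (5 mol%) and n-BuLi (10 mol%), THF, rt
Reagents that add atoms: trimethylaluminium, C[Al](C)C
Why: Water-accelerated Negishi methylalumination (syn, Me on the internal carbon, fast enough at low temperature to spare the methyl ester) followed by nickel-catalysed coupling of the alkenylalane with the benzylic chloride, with retention, should build the (E)-C2'=C3' alkene and attach ring A in one flask.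

Step 14
Reactants: 19 methyl (4E,6S,8E)-6-[(tert-butyldimethylsilyl)oxy]-10-(2,5-dimethoxy-3-methylphenyl)-4,8-dimethyldeca-4,8-dienoate
Product: 20 (4E,6S,8E)-6-[(tert-butyldimethylsilyl)oxy]-10-(2,5-dimethoxy-3-methylphenyl)-4,8-dimethyldeca-4,8-dienoic acid
Conditions: LiOH·H2O, THF/MeOH/H2O, 0 °C to rt; then 0.5 M HCl to pH 4, 0 °C
Reagents that add atoms: lithium hydroxide, [Li+].[OH-]
Why: Saponification of the unhindered methyl ester should leave the secondary silyl ether, the aryl methyl ethers and the non-conjugated alkenes unchanged.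

Step 15
Reactants: 20 (4E,6S,8E)-6-[(tert-butyldimethylsilyl)oxy]-10-(2,5-dimethoxy-3-methylphenyl)-4,8-dimethyldeca-4,8-dienoic acid
Product: 21 1,3-dioxoisoindolin-2-yl (4E,6S,8E)-6-[(tert-butyldimethylsilyl)oxy]-10-(2,5-dimethoxy-3-methylphenyl)-4,8-dimethyldeca-4,8-dienoate
Conditions: N-hydroxyphthalimide (1.1 equiv), N,N'-diisopropylcarbodiimide (1.1 equiv), 4-(dimethylamino)pyridine (0.1 equiv), CH2Cl2, rt
Reagents that add atoms: N-hydroxyphthalimide, O=C1c2ccccc2C(=O)N1O
Why: Carbodiimide esterification (Steglich type) should give the redox-active N-acyloxyphthalimide, which is stable to chromatography.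

Step 16
Reactants: 21 1,3-dioxoisoindolin-2-yl (4E,6S,8E)-6-[(tert-butyldimethylsilyl)oxy]-10-(2,5-dimethoxy-3-methylphenyl)-4,8-dimethyldeca-4,8-dienoate; 4 (E)-1-iodo-2,6-dimethylhepta-1,5-diene (2 equiv)
Product: 22 tert-butyl{[(2E,5S,6E,10E)-1-(2,5-dimethoxy-3-methylphenyl)-3,7,11,15-tetramethylhexadeca-2,6,10,14-tetraen-5-yl]oxy}dimethylsilane
Conditions: NiCl2·6H2O (10 mol%), 2,2'-bipyridine (10 mol%), AgNO3 (0.3 equiv), DMF, undivided cell, sacrificial Mg anode, reticulated vitreous carbon cathode, constant current, rt
Reagents that add atoms: none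
Why: Cathodically generated low-valent nickel–bipyridine inserts into the C–I bond of 4 with retention of geometry, while single-electron reduction of 21 (at nickel or at the silver-coated cathode) causes N–O cleavage and loss of CO2 to give the primary C9' radical; the radical is captured by the alkenylnickel species and reductive elimination from the resulting trivalent nickel centre forms the C9'–C10' bond. The closest known reaction type is the nickel-catalysed electroreductive decarboxylative alkenylation of redox-active esters with alkenyl iodides, a cross-electrophile coupling used for polyene terpenoid chains and the reductive counterpart of the coupling of such esters with alkenylzinc reagents. No ring is closed and no stereocentre is created: C5' is remote from the radical site, and the C10'=C11' geometry set in step 2 is transferred unchanged because oxidative addition and reductive elimination at the alkenyl carbon are stereoretentive. The step needs cross-coupling to win over hydrodecarboxylation of 21 and homocoupling of 4, which the excess of the simple iodide and the slow, current-controlled release of the radical should secure. It also needs the radical not to rearrange: 3-exo closure onto C7' is reversible and unproductive, and the (E)-C6'=C7' alkene holds the C5'–H out of reach of 1,5-hydrogen transfer. The silyl ether, the aryl methyl ethers and the trisubstituted alkenes are inert to the mildly reducing, non-basic medium.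

Step 17
Reactants: 22 tert-butyl{[(2E,5S,6E,10E)-1-(2,5-dimethoxy-3-methylphenyl)-3,7,11,15-tetramethylhexadeca-2,6,10,14-tetraen-5-yl]oxy}dimethylsilane
Product: 24 2-{(2E,5S,6E,10E)-5-[(tert-butyldimethylsilyl)oxy]-3,7,11,15-tetramethylhexadeca-2,6,10,14-tetraen-1-yl}-6-methylbenzene-1,4-diol, via quinone 23 (not isolated)
Conditions: (NH4)2Ce(NO3)6 (2.5 equiv), MeCN/H2O 2:1, 0 °C, 15 min; extraction; then Na2S2O4, Et2O/H2O, rt, argon
Reagents that add atoms: water, O
Why: Oxidative demethylation of the hydroquinone dimethyl ether by tetravalent cerium (two one-electron oxidations, addition of water, loss of methanol) should give the 1,4-benzoquinone, which dithionite reduces to the hydroquinone, while the silyl ether shields C5' from acid-promoted ionisation during the short exposure.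

Step 18
Reactants: 24 2-{(2E,5S,6E,10E)-5-[(tert-butyldimethylsilyl)oxy]-3,7,11,15-tetramethylhexadeca-2,6,10,14-tetraen-1-yl}-6-methylbenzene-1,4-diol
Product: 25 2-[(2E,5S,6E,10E)-5-hydroxy-3,7,11,15-tetramethylhexadeca-2,6,10,14-tetraen-1-yl]-6-methylbenzene-1,4-diol
Conditions: Bu4NF (3 equiv), AcOH (3 equiv), degassed THF, 0 °C to rt, argon; work-up with aq. NH4Cl/Na2S2O4
Reagents that add atoms: none
Why: Fluoride-mediated desilylation buffered with acetic acid should free the C5' alcohol without base-promoted air oxidation of the hydroquinone and without touching the stereocentre.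

**Compound list**

1 | 5-bromo-2-methylpent-2-ene | CC(C)=CCCBr | starting material
2 | 6-methylhept-5-en-1-yne | CC(C)=CCCC#C | intermediate
3 | (E)-(2,6-dimethylhepta-1,5-dien-1-yl)dimethylalane | CC(C)=CCC/C(C)=C/[Al](C)C | intermediate
4 | (E)-1-iodo-2,6-dimethylhepta-1,5-diene | CC(C)=CCC/C(C)=C/I | intermediate
5 | 4-methoxy-2-methylphenol | COc1ccc(O)c(C)c1 | starting material
6 | 2-hydroxy-5-methoxy-3-methylbenzaldehyde | COc1cc(C)c(O)c(C=O)c1 | intermediate
7 | 2,5-dimethoxy-3-methylbenzaldehyde | COc1cc(C)c(OC)c(C=O)c1 | intermediate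
8 | (2,5-dimethoxy-3-methylphenyl)methanol | COc1cc(C)c(OC)c(CO)c1 | intermediate
9 | 1-(chloromethyl)-2,5-dimethoxy-3-methylbenzene | COc1cc(C)c(OC)c(CCl)c1 | intermediate
10 | geranyl acetate, (2E)-3,7-dimethylocta-2,6-dien-1-yl acetate | CC(C)=CCC/C(C)=C/COC(C)=O | starting material
11 | (2E)-3-methyl-6-oxohex-2-en-1-yl acetate | O=CCC/C(C)=C/COC(C)=O | intermediate
12 | (4E)-6-acetoxy-4-methylhex-4-enoic acid | OC(=O)CC/C(C)=C/COC(C)=O | intermediate
13 | methyl (4E)-6-acetoxy-4-methylhex-4-enoate | COC(=O)CC/C(C)=C/COC(C)=O | intermediate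
14 | methyl (4E)-6-hydroxy-4-methylhex-4-enoate | COC(=O)CC/C(C)=C/CO | intermediate
15 | methyl (4E)-4-methyl-6-oxohex-4-enoate | COC(=O)CC/C(C)=C/C=O | intermediate
16 | methyl (4E,6S)-6-hydroxy-4-methylnon-4-en-8-ynoate | COC(=O)CC/C(C)=C/[C@@H](O)CC#C | intermediate
17 | methyl (4E,6S)-6-[(tert-butyldimethylsilyl)oxy]-4-methylnon-4-en-8-ynoate | COC(=O)CC/C(C)=C/[C@@H](O[Si](C)(C)C(C)(C)C)CC#C | intermediate
18 | methyl (4E,6S,8E)-6-[(tert-butyldimethylsilyl)oxy]-9-(dimethylalumanyl)-4,8-dimethylnona-4,8-dienoate | COC(=O)CC/C(C)=C/[C@@H](O[Si](C)(C)C(C)(C)C)C/C(C)=C/[Al](C)C | intermediate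
19 | methyl (4E,6S,8E)-6-[(tert-butyldimethylsilyl)oxy]-10-(2,5-dimethoxy-3-methylphenyl)-4,8-dimethyldeca-4,8-dienoate | COC(=O)CC/C(C)=C/[C@@H](O[Si](C)(C)C(C)(C)C)C/C(C)=C/Cc1cc(OC)cc(C)c1OC | intermediate
20 | (4E,6S,8E)-6-[(tert-butyldimethylsilyl)oxy]-10-(2,5-dimethoxy-3-methylphenyl)-4,8-dimethyldeca-4,8-dienoic acid | OC(=O)CC/C(C)=C/[C@@H](O[Si](C)(C)C(C)(C)C)C/C(C)=C/Cc1cc(OC)cc(C)c1OC | intermediate
21 | 1,3-dioxoisoindolin-2-yl (4E,6S,8E)-6-[(tert-butyldimethylsilyl)oxy]-10-(2,5-dimethoxy-3-methylphenyl)-4,8-dimethyldeca-4,8-dienoate | O=C(CC/C(C)=C/[C@@H](O[Si](C)(C)C(C)(C)C)C/C(C)=C/Cc1cc(OC)cc(C)c1OC)ON1C(=O)c2ccccc2C1=O | intermediate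
22 | tert-butyl{[(2E,5S,6E,10E)-1-(2,5-dimethoxy-3-methylphenyl)-3,7,11,15-tetramethylhexadeca-2,6,10,14-tetraen-5-yl]oxy}dimethylsilane | CC(C)=CCC/C(C)=C/CC/C(C)=C/[C@@H](O[Si](C)(C)C(C)(C)C)C/C(C)=C/Cc1cc(OC)cc(C)c1OC | intermediate
23 | 2-{(2E,5S,6E,10E)-5-[(tert-butyldimethylsilyl)oxy]-3,7,11,15-tetramethylhexadeca-2,6,10,14-tetraen-1-yl}-6-methylcyclohexa-2,5-diene-1,4-dione | CC(C)=CCC/C(C)=C/CC/C(C)=C/[C@@H](O[Si](C)(C)C(C)(C)C)C/C(C)=C/CC1=CC(=O)C=C(C)C1=O | intermediate
24 | 2-{(2E,5S,6E,10E)-5-[(tert-butyldimethylsilyl)oxy]-3,7,11,15-tetramethylhexadeca-2,6,10,14-tetraen-1-yl}-6-methylbenzene-1,4-diol | CC(C)=CCC/C(C)=C/CC/C(C)=C/[C@@H](O[Si](C)(C)C(C)(C)C)C/C(C)=C/Cc1cc(O)cc(C)c1O | intermediate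
25 | 2-[(2E,5S,6E,10E)-5-hydroxy-3,7,11,15-tetramethylhexadeca-2,6,10,14-tetraen-1-yl]-6-methylbenzene-1,4-diol | CC(C)=CCC/C(C)=C/CC/C(C)=C/[C@@H](O)C/C(C)=C/Cc1cc(O)cc(C)c1O | target

**Step count and risks**

Total step count: 18. Longest linear sequence: 12 steps (steps 7 to 18, from geranyl acetate 10 to 25).

Steps most likely to fail:

Step 16. The radical may be reduced further before nickel captures it (hydrodecarboxylation), the alkenyl iodide may homocouple, or the cathode may passivate so that the ester is consumed unproductively. Fallback, a polar palladium coupling in place of the radical union: acid 20 is converted with N-hydroxypyridine-2-thione and dicyclohexylcarbodiimide into the N-acyloxypyridine-2-thione (Barton ester) F1. Photolysis in the presence of CHI3 gives the homoallylic iodide F2 by decarboxylative iodination. Zinc insertion (Zn dust, LiCl, THF) gives the alkylzinc iodide F3, and Pd(PPh3)4-catalysed Negishi coupling with 4 gives 22, where the route is rejoined.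

Step 13. The aluminium reagent may attack the methyl ester, methylalumination may be incomplete or insufficiently regioselective, or the benzylic chloride may homocouple or take up a methyl group at nickel. Fallback, an isolated electrophile and a benzylic nucleophile in place of the one-flask alane coupling: starting from 17, the alkenylalane 18 is quenched with I2 and the alkenyl iodide F4 is purified. Separately 9 is converted with Zn dust/LiCl in THF into the benzylzinc chloride F5. Pd(PPh3)4-catalysed Negishi coupling of F4 with F5 gives 19, where the route is rejoined.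

Step 17. The acidic cerium medium may cleave the allylic silyl ether and ionise C5', the arene may dimerise oxidatively, or the freed hydroquinone may cyclise onto C2'=C3'. Fallback, oxidation in basic medium at an electrode instead of by a metal oxidant in acid: starting from 22, anodic oxidation (Pt anode, 1% KOH in MeOH, 0 °C) gives the quinone bis(dimethyl ketal) F6. Brief hydrolysis with aqueous oxalic acid on silica gel in CH2Cl2 gives the quinone 23, where the route is rejoined before the dithionite reduction to 24.

**Further compounds**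

F1 | step 16 | 2-thioxopyridin-1(2H)-yl (4E,6S,8E)-6-[(tert-butyldimethylsilyl)oxy]-10-(2,5-dimethoxy-3-methylphenyl)-4,8-dimethyldeca-4,8-dienoate | O=C(CC/C(C)=C/[C@@H](O[Si](C)(C)C(C)(C)C)C/C(C)=C/Cc1cc(OC)cc(C)c1OC)On1ccccc1=S
F2 | step 16 | tert-butyl{[(2E,5S,6E)-1-(2,5-dimethoxy-3-methylphenyl)-9-iodo-3,7-dimethylnona-2,6-dien-5-yl]oxy}dimethylsilane | ICC/C(C)=C/[C@@H](O[Si](C)(C)C(C)(C)C)C/C(C)=C/Cc1cc(OC)cc(C)c1OC
F3 | step 16 | {(3E,5S,7E)-5-[(tert-butyldimethylsilyl)oxy]-9-(2,5-dimethoxy-3-methylphenyl)-3,7-dimethylnona-3,7-dien-1-yl}zinc iodide | I[Zn]CC/C(C)=C/[C@@H](O[Si](C)(C)C(C)(C)C)C/C(C)=C/Cc1cc(OC)cc(C)c1OC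
F4 | step 13 | methyl (4E,6S,8E)-6-[(tert-butyldimethylsilyl)oxy]-9-iodo-4,8-dimethylnona-4,8-dienoate | COC(=O)CC/C(C)=C/[C@@H](O[Si](C)(C)C(C)(C)C)C/C(C)=C/I
F5 | step 13 | (2,5-dimethoxy-3-methylbenzyl)zinc chloride | COc1cc(C)c(OC)c(C[Zn]Cl)c1
F6 | step 17 | tert-butyl{[(2E,5S,6E,10E)-3,7,11,15-tetramethyl-1-(3,3,6,6-tetramethoxy-5-methylcyclohexa-1,4-dien-1-yl)hexadeca-2,6,10,14-tetraen-5-yl]oxy}dimethylsilane | CC(C)=CCC/C(C)=C/CC/C(C)=C/[C@@H](O[Si](C)(C)C(C)(C)C)C/C(C)=C/CC1=CC(OC)(OC)C=C(C)C1(OC)OC
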